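**Retrosynthetic overview**
1. Target 17 ⇐ epoxy ester 16 by epoxide-to-allylic-alcohol opening (the presumed late tailoring event) ⇐ C6 acylation ⇐ hydroboration of the 5,6-alkene (sets the trans ring fusion, C5 and C6) ⇐ directed epoxidation, C10 reduction and isopropyl addition on enedione 8.
2. Hydroazulene 8 ⇐ spiro[4.5]decane 5 by a cationic 1,2-acyl shift that expands the six- to the seven-membered ring (acorenyl → daucyl cation logic); the spiro stereocentre becomes the quaternary C1.
3. Spirocycle 5 ⇐ 1,3-diketone 4 by enantioselective Conia-ene spirocyclisation ⇐ 3-methylcyclohexenone 1 + pent-4-ynoyl chloride 2.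
4. Ring order: six-membered ring (from 1) → spiro five-membered ring (step 2) → seven-membered ring by ring expansion (step 3), as in bisabolyl → acorenyl → daucyl.

Assumption 1: locants are daucane locants throughout (C1 methyl-bearing ring-fusion carbon, C2–C3 five-ring CH2, C4 isopropyl-bearing carbon, C5 ring-fusion CH, C6–C10 the other seven-ring carbons with C10 bonded to C1, C14 on C8, C15 on C1); α = face opposite the C1 methyl.
Assumption 2: the catalyst antipodes named in steps 2 and 5 follow the usual models; if the observed sense is opposite, the mirror-image catalyst (also commercial) is used.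

**Step 1**
Reactants: 1 3-methylcyclohex-2-en-1-one; 2 pent-4-ynoyl chloride
Product: 4 3-methyl-6-(pent-4-ynoyl)cyclohex-2-en-1-one, via lithium 5-methylcyclohexa-1,5-dien-1-olate 3 (not isolated)
Conditions: LiHMDS (2.1 equiv), toluene, −78 °C; then 2, −78 to 0 °C; 1 M HCl
Reagents that add atoms: lithium bis(trimethylsilyl)amide, [Li+].C[Si](C)(C)[N-][Si](C)(C)C (lithium, in 3 only)
Why: Claisen-type C-acylation of the kinetic cross-conjugated lithium enolate at the ring α′-carbon (daucane C5), the second equivalent of base trapping the acidic 1,3-diketone so that reaction stops after one acylation; the new centre is enolisable and of no consequence.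

**Step 2**
Reactants: 4 3-methyl-6-(pent-4-ynoyl)cyclohex-2-en-1-one
Product: 5 (5S)-8-methyl-4-methylidenespiro[4.5]dec-7-ene-1,6-dione
Conditions: [(R)-DTBM-SEGPHOS]Pd(OTf)2 (10 mol%), Yb(OTf)3 (20 mol%), AcOH, Et2O, 23 °C
Reagents that add atoms: none
Why: Catalytic enantioselective Conia-ene reaction (5-exo-dig carbocyclisation of the chelated palladium diketonate onto the ytterbium-activated terminal alkyne), in which the diketone carbon C5 bonds to the internal alkyne carbon C1 to give the acorane-type spirocycle with an exocyclic methylidene, the chiral diphosphine on the planar enolate setting the only stereocentre (spiro C5).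

**Step 3**
Reactants: 5 (5S)-8-methyl-4-methylidenespiro[4.5]dec-7-ene-1,6-dione
Product: 8 (8aS)-6,8a-dimethyl-1,2,5,8a-tetrahydroazulene-3,8-dione, via spiro tertiary carbocation 6 (not isolated), via ring-expanded carbocation 7 (not isolated)
Conditions: TfOH (20 mol%), (CF3)2CHOH–CH2Cl2, 0 to 25 °C
Reagents that add atoms: none
Why: Proposed new method: Markovnikov protonation of the methylidene gives tertiary cation 6 at C1 beside the spiro carbon, the enone acyl carbon C10 then makes a suprafacial Wagner–Meerwein 1,2-shift from C5 to C1 (a C6 alkyl shift would put the cation between two carbonyls and a C4 acyl shift would contract the cyclopentanone) to give cation 7, which is discharged by loss of H6 (through the enol of the C4 ketone it is a 2-hydroxyallyl cation) to the conjugated alkylidenecyclopentanone, the reversible alkene protonation in a non-nucleophilic medium funnelling material to this thermodynamic sink; C10 stays on its own face so the C5 configuration of 5 becomes the quaternary C1 configuration (1S) of 8; the closest known reaction types are acid-promoted 1,2-acyl shifts of β-acyl carbocations (epoxy ketone to 1,3-diketone ring expansions) and the acorenyl-to-daucyl cation ring expansion of daucane biosynthesis.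

**Step 4**
Reactants: 8 (8aS)-6,8a-dimethyl-1,2,5,8a-tetrahydroazulene-3,8-dione; 9 isopropylmagnesium chloride
Product: 10 (1S,4R)-4-hydroxydauca-5,8-dien-10-one
Conditions: anhydrous CeCl3, THF, −78 °C; aq. NH4Cl
Reagents that add atoms: none
Why: Organocerium 1,2-addition (Imamoto conditions, which suppress enolisation at the doubly allylic C7 and conjugate addition), chemoselective for the cyclopentenone-type C4 carbonyl because the C10 carbonyl is shielded by the quaternary C1 and deactivated as a β,β-disubstituted enone, the nucleophile entering anti to the pseudo-axial angular methyl (α-face) so that the tertiary hydroxyl is β (4R).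

**Step 5**
Reactants: 10 (1S,4R)-4-hydroxydauca-5,8-dien-10-one
Product: 11 (1S,4R,10R)-dauca-5,8-diene-4,10-diol
Conditions: (S)-Me-CBS (20 mol%), catecholborane, toluene, −78 °C; aq. NaOH
Reagents that add atoms: none
Why: Corey–Bakshi–Shibata reduction in which, with quaternary C1 as the large and vinylic C9 as the small substituent, the (S)-oxazaborolidine delivers hydride to the β-face of C10 against the substrate preference for attack anti to the angular methyl, giving the 10α (10R) allylic alcohol, while catecholborane leaves the trisubstituted alkenes untouched.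

**Step 6**
Reactants: 11 (1S,4R,10R)-dauca-5,8-diene-4,10-diol
Product: 12 (1S,4R,8R,9S,10S)-8,9-epoxydauc-5-ene-4,10-diol
Conditions: VO(acac)2 (5 mol%), t-BuOOH (1.1 equiv), CH2Cl2, 0 °C
Reagents that add atoms: tert-butyl hydroperoxide, CC(C)(C)OO
Why: Vanadium-catalysed hydroxyl-directed epoxidation of a cyclic allylic alcohol, the C10 α-hydroxyl delivering oxygen to the α-face of the 8,9-alkene (cis epoxy alcohol, 8R,9S), whereas the 5,6-alkene is spared because its tertiary C4 hydroxyl directs to the β-face that the angular methyl blocks.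

**Step 7**
Reactants: 12 (1S,4R,8R,9S,10S)-8,9-epoxydauc-5-ene-4,10-diol
Product: 14 (1S,4R,5S,6S,8R,9S,10S)-8,9-epoxydaucane-4,6,10-triol, via C6 alkylborane 13 (not isolated)
Conditions: BH3·THF, THF, 0 °C; then H2O2, aq. NaOAc, 0 to 23 °C
Reagents that add atoms: borane–tetrahydrofuran, B.C1CCOC1 (boron, in 13 only); hydrogen peroxide, OO
Why: Hydroboration–oxidation, in which borane adds syn across the trisubstituted 5,6-alkene with boron at the less substituted C6 from the α-face, anti to both the angular methyl and the allylic C4 hydroxyl (as in the hydroboration of steroidal 5-enes), setting the trans ring fusion (5S) and the 6α-hydroxyl (6S) in one operation, the buffered peroxide avoiding Payne migration of the epoxy alcohol.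

**Step 8**
Reactants: 14 (1S,4R,5S,6S,8R,9S,10S)-8,9-epoxydaucane-4,6,10-triol; 15 3-methylbutanoyl chloride
Product: 16 (1S,4R,5S,6S,8R,9S,10S)-8,9-epoxy-4,10-dihydroxydaucan-6-yl 3-methylbutanoate
Conditions: pyridine, DMAP (cat.), CH2Cl2, −20 °C
Reagents that add atoms: none
Why: DMAP-catalysed esterification under kinetic control, the C6 secondary hydroxyl reacting in preference to the C10 hydroxyl (neopentylic, next to quaternary C1 and flanked by the epoxide) and to the unreactive tertiary C4 hydroxyl, with no stereocentre touched.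

**Step 9**
Reactants: 16 (1S,4R,5S,6S,8R,9S,10S)-8,9-epoxy-4,10-dihydroxydaucan-6-yl 3-methylbutanoate
Product: 17 (1S,4R,5S,6S,9R,10S)-4,9,10-trihydroxydauc-8(14)-en-6-yl 3-methylbutanoate
Conditions: Cp2TiCl2 (2.5 equiv), Mn dust, THF, 23 °C; aq. NH4Cl
Reagents that add atoms: none
Why: Titanocene-mediated epoxide isomerisation (Nugent–RajanBabu reagent), in which single-electron opening of the trisubstituted epoxide gives the tertiary C8 radical with the C9–O bond intact and trapping by a second Cp2TiCl followed by β-hydride elimination from the methyl group gives the exocyclic 8(14)-alkene and the 9α-allylic alcohol with retention at C9, the ester and free hydroxyls being tolerated.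

**Compound list**
1 | 3-methylcyclohex-2-en-1-one | CC1=CC(=O)CCC1 | starting material
2 | pent-4-ynoyl chloride | C#CCCC(=O)Cl | starting material
3 | lithium 5-methylcyclohexa-1,5-dien-1-olate (kinetic enolate of 1) | [Li+].[O-]C1=CCCC(C)=C1 | intermediate
4 | 3-methyl-6-(pent-4-ynoyl)cyclohex-2-en-1-one (ring C6 racemic, enolisable) | CC1=CC(=O)C(C(=O)CCC#C)CC1 | intermediate
5 | (5S)-8-methyl-4-methylidenespiro[4.5]dec-7-ene-1,6-dione | C=C1CCC(=O)[C@@]12C(=O)C=C(C)CC2 | intermediate
6 | (5S)-4,8-dimethyl-1,6-dioxospiro[4.5]dec-7-en-4-ylium (tertiary cation at daucane C1) | C[C+]1CCC(=O)[C@@]12C(=O)C=C(C)CC2 | intermediate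
7 | 3a-carbenium ion of (8aS)-6,8a-dimethyl-1,2,3a,4,5,8a-hexahydroazulene-3,8-dione (cation at daucane C5) | CC1=CC(=O)[C@@]2(C)CCC(=O)[C+]2CC1 | intermediate
8 | (8aS)-6,8a-dimethyl-1,2,5,8a-tetrahydroazulene-3,8-dione (daucane skeleton without the isopropyl group; 4,10-dione, 5,8-diene, 1S) | CC1=CC(=O)[C@@]2(C)CCC(=O)C2=CC1 | intermediate
9 | isopropylmagnesium chloride | CC(C)[Mg]Cl | starting material
10 | (1S,4R)-4-hydroxydauca-5,8-dien-10-one | CC1=CC(=O)[C@@]2(C)CC[C@@](O)(C(C)C)C2=CC1 | intermediate
11 | (1S,4R,10R)-dauca-5,8-diene-4,10-diol | CC1=C[C@@H](O)[C@@]2(C)CC[C@@](O)(C(C)C)C2=CC1 | intermediate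
12 | (1S,4R,8R,9S,10S)-8,9-epoxydauc-5-ene-4,10-diol | C[C@]12O[C@H]1[C@@H](O)[C@@]3(C)CC[C@@](O)(C(C)C)C3=CC2 | intermediate
13 | 6α-boryl adduct of 12 (C6–BH2, both hydroxyls as O–BH2) | C[C@]12O[C@H]1[C@@H](OB)[C@@]3(C)CC[C@@](OB)(C(C)C)[C@@H]3[C@@H](B)C2 | intermediate
14 | (1S,4R,5S,6S,8R,9S,10S)-8,9-epoxydaucane-4,6,10-triol | C[C@]12O[C@H]1[C@@H](O)[C@@]3(C)CC[C@@](O)(C(C)C)[C@@H]3[C@@H](O)C2 | intermediate
15 | 3-methylbutanoyl chloride (isovaleryl chloride) | CC(C)CC(=O)Cl | starting material
16 | (1S,4R,5S,6S,8R,9S,10S)-8,9-epoxy-4,10-dihydroxydaucan-6-yl 3-methylbutanoate | C[C@]12O[C@H]1[C@@H](O)[C@@]3(C)CC[C@@](O)(C(C)C)[C@@H]3[C@@H](OC(=O)CC(C)C)C2 | intermediate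
17 | (1S,4R,5S,6S,9R,10S)-4,9,10-trihydroxydauc-8(14)-en-6-yl 3-methylbutanoate (CNP0204264.1) | C=C1C[C@H](OC(=O)CC(C)C)[C@@H]2[C@](C)(CC[C@@]2(O)C(C)C)[C@H](O)[C@@H]1O | target

**Total step count:** 9. **Longest linear sequence:** 9 steps (1 → 17).

**Steps most likely to fail, with fallbacks**

Step 3 is the least secure: the acyl shift passes through a cation next to the C4 carbonyl, and 6 may simply eliminate. The fallback sets out from 5 and comes back at 8. Reduction of only the saturated cyclopentanone carbonyl (NaBH4, MeOH, −78 °C) gives (5S)-1-hydroxy-8-methyl-4-methylidenespiro[4.5]dec-7-en-6-one F1. The same acid treatment then ends by a 1,2-hydride shift from the carbinol carbon (pinacol-type termination, no α-acyl cation) to give (8aS)-6,8a-dimethyl-1,2,3a,4,5,8a-hexahydroazulene-3,8-dione F2. Acid-mediated bromination at the more substituted α-carbon (pyridinium tribromide, AcOH) gives (8aR)-3a-bromo-6,8a-dimethyl-1,2,3a,4,5,8a-hexahydroazulene-3,8-dione F3, and dehydrobromination (Li2CO3, LiBr, DMF, 120 °C) gives 8.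

Step 2 is second: enantioselective Conia-ene closure with the alkyne tethered through an acyl carbon has no direct precedent. The fallback sets out from 4 and comes back at 5. A Ph3PAuCl/AgOTf-catalysed Conia-ene reaction gives racemic 8-methyl-4-methylidenespiro[4.5]dec-7-ene-1,6-dione F4, which is resolved by preparative chromatography on a chiral stationary phase to give 5.

Step 5 is third: reagent control must override hydride attack anti to the angular methyl. The fallback sets out from 10 and comes back at 11. Luche reduction (NaBH4, CeCl3, MeOH, −78 °C) gives the substrate-controlled (1S,4R,10S)-dauca-5,8-diene-4,10-diol F5. Mitsunobu inversion (4-nitrobenzoic acid, PPh3, DIAD, THF), as used on 17β-hydroxy steroids, gives (1S,4R,10R)-4-hydroxydauca-5,8-dien-10-yl 4-nitrobenzoate F6, and methanolysis (K2CO3, MeOH) gives 11.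

**Further compounds**
F1 | step 3 | (5S)-1-hydroxy-8-methyl-4-methylidenespiro[4.5]dec-7-en-6-one (both carbinol epimers) | C=C1CCC(O)[C@@]12C(=O)C=C(C)CC2
F2 | step 3 | (8aS)-6,8a-dimethyl-1,2,3a,4,5,8a-hexahydroazulene-3,8-dione (both C3a epimers) | CC1=CC(=O)[C@@]2(C)CCC(=O)C2CC1
F3 | step 3 | (8aR)-3a-bromo-6,8a-dimethyl-1,2,3a,4,5,8a-hexahydroazulene-3,8-dione (both C3a epimers) | CC1=CC(=O)[C@@]2(C)CCC(=O)C2(Br)CC1
F4 | step 2 | racemic 8-methyl-4-methylidenespiro[4.5]dec-7-ene-1,6-dione | C=C1CCC(=O)C12C(=O)C=C(C)CC2
F5 | step 5 | (1S,4R,10S)-dauca-5,8-diene-4,10-diol | CC1=C[C@H](O)[C@@]2(C)CC[C@@](O)(C(C)C)C2=CC1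
F6 | step 5 | (1S,4R,10R)-4-hydroxydauca-5,8-dien-10-yl 4-nitrobenzoate | CC1=C[C@@H](OC(=O)c3ccc(cc3)[N+](=O)[O-])[C@@]2(C)CC[C@@](O)(C(C)C)C2=CC1
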